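**Plan**

- Ring A carries the ester carbon on C1 and the benzophenone carbonyl on the neighbouring C2, with the C3 methoxy group flanking C2. This is the pattern a 3-methoxybenzyne gives when a carbon nucleophile enters at C1 and a carbon electrophile at C2.
- The retrosynthesis cuts the ring A C1–carboxyl carbon bond and the ring A C2–carbonyl carbon bond, after taking the ketone back to a carbinol locked in a lactone.
- This leaves three pieces: an o-silylaryl triflate for ring A, a fully substituted ring B benzaldehyde, and tert-butyl isocyanide as the carboxyl carbon.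
- Forward, ring A is prepared from 5-bromovanillin (steps 1–4) and ring B from orcinol (steps 5–7). They are joined in step 8, which closes the only new ring, a five-membered iminolactone.
- The ring is hydrolysed to the phthalide, then opened by oxidation of the benzylic carbon; esterification and removal of the three MOM groups finish the route.
- The target is achiral. The single stereocenter made in step 8 is racemic and is erased in step 10.

Key step: step 8

Remark: keto acid 24 is drawn open-chain; it may rest as its lactol tautomer, which gives the same carboxylate under the basic conditions of step 11.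

**Route**

Step 1
Reactants: 1 5-bromovanillin
Product: 3 2-bromo-6-methoxybenzene-1,4-diol, via aryl formate 2 (not isolated)
Conditions: 30% aq. H2O2, NaOH, H2O/THF, 0 °C to rt, under N2
Reagents that add atoms: hydrogen peroxide, OO
Why: Dakin oxidation, in which the para-hydroxy group drives aryl migration in the peroxide adduct of the aldehyde and the resulting formate 2 is saponified in the same alkaline medium.

Step 2
Reactants: 3 2-bromo-6-methoxybenzene-1,4-diol
Product: 4 1-bromo-3-methoxy-2,5-bis(trimethylsilyloxy)benzene
Conditions: HN(SiMe3)2, THF, reflux; concentrate under vacuum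
Reagents that add atoms: hexamethyldisilazane, C[Si](C)(C)N[Si](C)(C)C
Why: O-silylation of phenols with hexamethyldisilazane caps both hydroxyls, so they need not be told apart, and places silicon on the oxygen next to bromine for the coming O-to-C shift.

Step 3
Reactants: 4 1-bromo-3-methoxy-2,5-bis(trimethylsilyloxy)benzene
Product: 8 4-hydroxy-2-methoxy-6-(trimethylsilyl)phenyl trifluoromethanesulfonate, via aryllithium 5 (not isolated), via lithium silylphenoxide 6 (not isolated), via silyl ether triflate 7 (not isolated)
Conditions: n-BuLi, THF, −78 °C; Tf2O, −78 °C; then 1 M HCl, THF, rt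
Reagents that add atoms: trifluoromethanesulfonic anhydride, O=S(=O)(OS(=O)(=O)C(F)(F)F)C(F)(F)F
Why: Bromine–lithium exchange next to the silyloxy group triggers a retro-Brook (1,3 O-to-C) silyl migration, the freed phenoxide is O-triflated, and dilute acid then hydrolyses the remaining aryl silyl ether while the aryl–silicon bond, meta to both oxygen donors, should resist protodesilylation.

Step 4
Reactants: 8 4-hydroxy-2-methoxy-6-(trimethylsilyl)phenyl trifluoromethanesulfonate
Product: 9 2-methoxy-4-(methoxymethoxy)-6-(trimethylsilyl)phenyl trifluoromethanesulfonate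
Conditions: MOMCl, i-Pr2NEt, CH2Cl2, 0 °C to rt
Reagents that add atoms: chloromethyl methyl ether, COCCl
Why: O-alkylation of the single remaining phenol with chloromethyl methyl ether under amine base (MOM ether formation), conditions to which the aryl triflate and the aryl silane are inert.

Step 5
Reactants: 10 orcinol
Product: 11 4-chloro-5-methylbenzene-1,3-diol
Conditions: SO2Cl2 (1.0 equiv), Et2O, 0 °C to rt
Reagents that add atoms: sulfuryl chloride, O=S(=O)(Cl)Cl
Why: Electrophilic aromatic chlorination of the resorcinol favours C4, ortho to one hydroxyl and para to the other, over the more crowded C2 between the hydroxyls, with one equivalent of reagent and low temperature holding back dichlorination.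

Step 6
Reactants: 11 4-chloro-5-methylbenzene-1,3-diol
Product: 12 2-chloro-1,5-bis(methoxymethoxy)-3-methylbenzene
Conditions: MOMCl (2.5 equiv), i-Pr2NEt, CH2Cl2, 0 °C to reflux
Reagents that add atoms: chloromethyl methyl ether, COCCl
Why: Double MOM ether formation on the two phenols under amine base gives ethers that withstand organolithium reagents and direct the coming metalation.

Step 7
Reactants: 12 2-chloro-1,5-bis(methoxymethoxy)-3-methylbenzene
Product: 15 3-chloro-2,6-bis(methoxymethoxy)-4-methylbenzaldehyde, via aryllithium 13 (not isolated), via lithium hemiaminal alkoxide 14 (not isolated)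
Conditions: n-BuLi, TMEDA, THF, 0 °C; DMF, 0 °C to rt; then H2O
Reagents that add atoms: N,N-dimethylformamide, CN(C)C=O
Why: Directed ortho-metalation removes the ring hydrogen between the two MOM ethers, the most acidic and doubly chelated site (no hydrogen lies ortho to chlorine, so no aryne can form), and the aryllithium is formylated with DMF.

Step 8
Reactants: 9 2-methoxy-4-(methoxymethoxy)-6-(trimethylsilyl)phenyl trifluoromethanesulfonate; 15 3-chloro-2,6-bis(methoxymethoxy)-4-methylbenzaldehyde; 16 tert-butyl isocyanide
Product: 20 rac-N-tert-butyl-3-[3-chloro-2,6-bis(methoxymethoxy)-4-methylphenyl]-4-methoxy-6-(methoxymethoxy)isobenzofuran-1(3H)-imine, via aryne 17 (not isolated), via nitrilium aryl anion 18 (not isolated), via nitrilium alkoxide 19 (not isolated)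
Conditions: KF, 18-crown-6, THF, 0 °C to rt (9 and 16 in 1.5-fold excess over 15)
Reagents that add atoms: none
Why: Fluoride attacks silicon of 9 and expels triflate to give aryne 17, the isocyanide carbon of 16 adds to C1 (the aryne carbon distal to the methoxy group) to give zwitterion 18 with its aryl anion at C2, the anion adds to the carbonyl of 15, and the alkoxide of 19 closes onto the nitrilium carbon. This is the established three-component coupling of arynes, isocyanides and aldehydes to N-substituted iminoisobenzofurans, here applied to a 2,6-dialkoxybenzaldehyde. The furan ring closes by 5-exo-dig attack of the alkoxide oxygen on the nitrilium carbon. The carbinol carbon C3 forms with no controlling element and is racemic by design, since step 10 turns it into the achiral ketone carbon. The step needs regioselective addition to the unsymmetrical aryne, which the C3 methoxy group secures: its inductive pull and the ring distortion it causes make C1 the electrophilic terminus and stabilise the charge developing at C2, while the methoxymethoxy group on C5 is meta to C1 and does not oppose this. It also needs the aryl anion to take the aldehyde over a proton or a second isocyanide, which should be favoured by slow aryne release at 0 °C, dry THF and a non-enolisable aldehyde used as the limiting component.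

Step 9
Reactants: 20 rac-N-tert-butyl-3-[3-chloro-2,6-bis(methoxymethoxy)-4-methylphenyl]-4-methoxy-6-(methoxymethoxy)isobenzofuran-1(3H)-imine
Product: 21 rac-3-[3-chloro-2,6-bis(methoxymethoxy)-4-methylphenyl]-4-methoxy-6-(methoxymethoxy)isobenzofuran-1(3H)-one
Conditions: AcOH/THF/H2O (3:1:1), rt
Reagents that add atoms: water, O
Why: Acid-catalysed hydrolysis of the cyclic imidate (protonation at nitrogen, addition of water, loss of tert-butylamine) should give the lactone under conditions too mild to cleave aryl MOM ethers.

Step 10
Reactants: 21 rac-3-[3-chloro-2,6-bis(methoxymethoxy)-4-methylphenyl]-4-methoxy-6-(methoxymethoxy)isobenzofuran-1(3H)-one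
Product: 24 2-[3-chloro-2,6-bis(methoxymethoxy)-4-methylbenzoyl]-3-methoxy-5-(methoxymethoxy)benzoic acid, via phthalide carbanion 22 (not isolated), via hydroperoxide salt 23 (not isolated)
Conditions: KN(SiMe3)2, THF, −78 °C; O2, P(OEt)3, −78 to 0 °C; then cold 1 M HCl to pH 3
Reagents that add atoms: dioxygen, O=O
Why: Carbanion autoxidation, in which the C3 hydrogen (doubly benzylic, alpha to the lactone oxygen and conjugated with the lactone carbonyl through ring A) is removed, anion 22 captures O2, P(OEt)3 reduces hydroperoxide 23, and the lactol alkoxide opens to the keto carboxylate, erasing the stereocenter.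

Step 11
Reactants: 24 2-[3-chloro-2,6-bis(methoxymethoxy)-4-methylbenzoyl]-3-methoxy-5-(methoxymethoxy)benzoic acid
Product: 25 methyl 2-[3-chloro-2,6-bis(methoxymethoxy)-4-methylbenzoyl]-3-methoxy-5-(methoxymethoxy)benzoate
Conditions: MeI, K2CO3, DMF, rt
Reagents that add atoms: iodomethane, CI
Why: SN2 O-alkylation of the carboxylate with iodomethane gives the open-chain methyl ester, whereas acid-catalysed esterification of such ortho-aroylbenzoic acids tends to give the cyclic pseudo-ester.

Step 12
Reactants: 25 methyl 2-[3-chloro-2,6-bis(methoxymethoxy)-4-methylbenzoyl]-3-methoxy-5-(methoxymethoxy)benzoate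
Product: 26 monochlorosulochrin, methyl 2-(3-chloro-2,6-dihydroxy-4-methylbenzoyl)-5-hydroxy-3-methoxybenzoate
Conditions: HCl (3 M in MeOH), 45 °C
Reagents that add atoms: none
Why: Acid-catalysed acetal exchange with methanol removes all three MOM ethers as dimethoxymethane, while the methyl ester is degenerate toward methanolysis and the aryl methyl ether, aryl chloride and diaryl ketone are stable.

**Compound list**

1 | 5-bromovanillin (3-bromo-4-hydroxy-5-methoxybenzaldehyde) | COc1cc(C=O)cc(Br)c1O | starting material
2 | 3-bromo-4-hydroxy-5-methoxyphenyl formate (aryl formate, not isolated) | COc1cc(OC=O)cc(Br)c1O | intermediate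
3 | 2-bromo-6-methoxybenzene-1,4-diol | COc1cc(O)cc(Br)c1O | intermediate
4 | 1-bromo-3-methoxy-2,5-bis(trimethylsilyloxy)benzene | COc1cc(O[Si](C)(C)C)cc(Br)c1O[Si](C)(C)C | intermediate
5 | 3-methoxy-2,5-bis(trimethylsilyloxy)phenyllithium (not isolated) | COc1cc(O[Si](C)(C)C)cc([Li])c1O[Si](C)(C)C | intermediate
6 | lithium 2-methoxy-6-(trimethylsilyl)-4-(trimethylsilyloxy)phenoxide (not isolated) | COc1cc(O[Si](C)(C)C)cc([Si](C)(C)C)c1[O-].[Li+] | intermediate
7 | 2-methoxy-6-(trimethylsilyl)-4-(trimethylsilyloxy)phenyl trifluoromethanesulfonate (not isolated) | COc1cc(O[Si](C)(C)C)cc([Si](C)(C)C)c1OS(=O)(=O)C(F)(F)F | intermediate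
8 | 4-hydroxy-2-methoxy-6-(trimethylsilyl)phenyl trifluoromethanesulfonate | COc1cc(O)cc([Si](C)(C)C)c1OS(=O)(=O)C(F)(F)F | intermediate
9 | 2-methoxy-4-(methoxymethoxy)-6-(trimethylsilyl)phenyl trifluoromethanesulfonate | COCOc1cc(OC)c(OS(=O)(=O)C(F)(F)F)c([Si](C)(C)C)c1 | intermediate
10 | orcinol (5-methylbenzene-1,3-diol) | Cc1cc(O)cc(O)c1 | starting material
11 | 4-chloro-5-methylbenzene-1,3-diol | Cc1cc(O)cc(O)c1Cl | intermediate
12 | 2-chloro-1,5-bis(methoxymethoxy)-3-methylbenzene | COCOc1cc(C)c(Cl)c(OCOC)c1 | intermediate
13 | 3-chloro-2,6-bis(methoxymethoxy)-4-methylphenyllithium (not isolated) | COCOc1cc(C)c(Cl)c(OCOC)c1[Li] | intermediate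
14 | lithium [3-chloro-2,6-bis(methoxymethoxy)-4-methylphenyl](dimethylamino)methanolate (not isolated) | COCOc1cc(C)c(Cl)c(OCOC)c1C([O-])N(C)C.[Li+] | intermediate
15 | 3-chloro-2,6-bis(methoxymethoxy)-4-methylbenzaldehyde | O=Cc1c(OCOC)cc(C)c(Cl)c1OCOC | intermediate
16 | tert-butyl isocyanide | [C-]#[N+]C(C)(C)C | starting material
17 | 3-methoxy-5-(methoxymethoxy)benzyne (not isolated) | COCOC1=CC#CC(OC)=C1 | intermediate
18 | N-tert-butyl-3-methoxy-5-(methoxymethoxy)benzonitrilium-2-ide, zwitterion (not isolated) | CC(C)(C)[N+]#Cc1cc(OCOC)cc(OC)[c-]1 | intermediate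
19 | rac-N-tert-butyl-2-{[3-chloro-2,6-bis(methoxymethoxy)-4-methylphenyl](oxido)methyl}-3-methoxy-5-(methoxymethoxy)benzonitrilium, zwitterion (not isolated) | CC(C)(C)[N+]#Cc1cc(OCOC)cc(OC)c1C([O-])c1c(OCOC)cc(C)c(Cl)c1OCOC | intermediate
20 | rac-N-tert-butyl-3-[3-chloro-2,6-bis(methoxymethoxy)-4-methylphenyl]-4-methoxy-6-(methoxymethoxy)isobenzofuran-1(3H)-imine | CC(C)(C)N=C1OC(c2c(OCOC)cc(C)c(Cl)c2OCOC)c2c(OC)cc(OCOC)cc12 | intermediate
21 | rac-3-[3-chloro-2,6-bis(methoxymethoxy)-4-methylphenyl]-4-methoxy-6-(methoxymethoxy)isobenzofuran-1(3H)-one | COCOc1cc(OC)c2c(c1)C(=O)OC2c1c(OCOC)cc(C)c(Cl)c1OCOC | intermediate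
22 | potassium 3-[3-chloro-2,6-bis(methoxymethoxy)-4-methylphenyl]-4-methoxy-6-(methoxymethoxy)-1-oxo-1,3-dihydroisobenzofuran-3-ide (not isolated) | COCOc1cc(OC)c2c(c1)C(=O)O[C-]2c1c(OCOC)cc(C)c(Cl)c1OCOC.[K+] | intermediate
23 | potassium salt of rac-3-[3-chloro-2,6-bis(methoxymethoxy)-4-methylphenyl]-3-hydroperoxy-4-methoxy-6-(methoxymethoxy)isobenzofuran-1(3H)-one (not isolated) | COCOc1cc(OC)c2c(c1)C(=O)OC2(O[O-])c1c(OCOC)cc(C)c(Cl)c1OCOC.[K+] | intermediate
24 | 2-[3-chloro-2,6-bis(methoxymethoxy)-4-methylbenzoyl]-3-methoxy-5-(methoxymethoxy)benzoic acid | COCOc1cc(OC)c(C(=O)c2c(OCOC)cc(C)c(Cl)c2OCOC)c(C(=O)O)c1 | intermediate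
25 | methyl 2-[3-chloro-2,6-bis(methoxymethoxy)-4-methylbenzoyl]-3-methoxy-5-(methoxymethoxy)benzoate | COCOc1cc(OC)c(C(=O)c2c(OCOC)cc(C)c(Cl)c2OCOC)c(C(=O)OC)c1 | intermediate
26 | monochlorosulochrin, methyl 2-(3-chloro-2,6-dihydroxy-4-methylbenzoyl)-5-hydroxy-3-methoxybenzoate (achiral) | COC(=O)c1cc(O)cc(OC)c1C(=O)c1c(O)cc(C)c(Cl)c1O | target

**Step count**

Total: 12 steps. Longest linear sequence: 9 steps (steps 1–4, then 8–12, from 5-bromovanillin); the ring B arm (steps 5–7) joins at step 8.

**Steps most likely to fail**

1. Step 8. The short-lived aryl anion may be protonated or may take up a second isocyanide before it adds to the hindered, electron-rich aldehyde. The fallback sets out from 9 and 15 and makes the same two bonds one after the other from the same aryne. Precursor 9 with CsF and I2 in MeCN at rt should give, by insertion of the aryne into the I–I bond, 1,2-diiodo-3-methoxy-5-(methoxymethoxy)benzene F1. Treatment with i-PrMgCl·LiCl in THF at −78 °C is expected to exchange the more crowded iodine beside the methoxy group and give 2-iodo-6-methoxy-4-(methoxymethoxy)phenylmagnesium chloride F2. This longer-lived nucleophile adds to aldehyde 15 to give rac-[3-chloro-2,6-bis(methoxymethoxy)-4-methylphenyl][2-iodo-6-methoxy-4-(methoxymethoxy)phenyl]methanol F3. Carbonylative lactonisation of the ortho-iodobenzylic alcohol with Pd(PPh3)4, CO (1 atm) and Et3N in DMF at 90 °C then comes back to the route at phthalide 21.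

2. Step 10. Deprotonation of the shielded methine may be slow, or the peroxide anion may fragment before it is reduced. The fallback sets out from 21 and moves the oxidation to the ring-opened alcohol. KOH in aqueous dioxane at 80 °C should open the lactone to potassium 2-{[3-chloro-2,6-bis(methoxymethoxy)-4-methylphenyl](hydroxy)methyl}-3-methoxy-5-(methoxymethoxy)benzoate F4. Its secondary diaryl carbinol is oxidised in the same alkaline solution with KMnO4 at 0 °C to rt. Careful acidification with cold dilute HCl comes back to the route at keto acid 24.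

3. Step 3. The spectator aryl silyl ether may be lost or may migrate during lithiation and triflation, so that the triflate ends up on the wrong oxygen. The fallback sets out from 3 and installs the MOM group before any silicon chemistry. One equivalent of MOMCl with i-Pr2NEt in CH2Cl2 at −20 °C should etherify the unhindered hydroxyl (the other is flanked by bromine and methoxy and hydrogen-bonded) to give 2-bromo-6-methoxy-4-(methoxymethoxy)phenol F5. HN(SiMe3)2 converts it to [2-bromo-6-methoxy-4-(methoxymethoxy)phenoxy]trimethylsilane F6. n-BuLi in THF at −78 °C gives 3-methoxy-5-(methoxymethoxy)-2-(trimethylsilyloxy)phenyllithium F7, which rearranges to lithium 2-methoxy-4-(methoxymethoxy)-6-(trimethylsilyl)phenoxide F8. Tf2O then comes back to the route at aryne precursor 9.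

**Further compounds**

F1 | step 8 | 1,2-diiodo-3-methoxy-5-(methoxymethoxy)benzene | COCOc1cc(OC)c(I)c(I)c1
F2 | step 8 | 2-iodo-6-methoxy-4-(methoxymethoxy)phenylmagnesium chloride | COCOc1cc(OC)c([Mg]Cl)c(I)c1
F3 | step 8 | rac-[3-chloro-2,6-bis(methoxymethoxy)-4-methylphenyl][2-iodo-6-methoxy-4-(methoxymethoxy)phenyl]methanol | COCOc1cc(OC)c(C(O)c2c(OCOC)cc(C)c(Cl)c2OCOC)c(I)c1
F4 | step 10 | potassium rac-2-{[3-chloro-2,6-bis(methoxymethoxy)-4-methylphenyl](hydroxy)methyl}-3-methoxy-5-(methoxymethoxy)benzoate | COCOc1cc(OC)c(C(O)c2c(OCOC)cc(C)c(Cl)c2OCOC)c(C(=O)[O-])c1.[K+]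
F5 | step 3 | 2-bromo-6-methoxy-4-(methoxymethoxy)phenol | COCOc1cc(OC)c(O)c(Br)c1
F6 | step 3 | [2-bromo-6-methoxy-4-(methoxymethoxy)phenoxy]trimethylsilane | COCOc1cc(OC)c(O[Si](C)(C)C)c(Br)c1
F7 | step 3 | 3-methoxy-5-(methoxymethoxy)-2-(trimethylsilyloxy)phenyllithium | COCOc1cc(OC)c(O[Si](C)(C)C)c([Li])c1
F8 | step 3 | lithium 2-methoxy-4-(methoxymethoxy)-6-(trimethylsilyl)phenoxide | COCOc1cc(OC)c([O-])c([Si](C)(C)C)c1.[Li+]
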